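**Strategy.** Chain numbering runs from the lactone carbonyl (C1) to the methyl group (C12). The tetrahydrofuran (O, C4, C5, C6, C7) is closed last, on a finished dihydropyranone, by oxidative allylic etherification: the C4 hydroxyl adds across a transposed C7=C8 alkene under phenylselenenyl chloride, and selenoxide elimination re-forms the alkene at C8=C9. The step exploits the allylic C7–O bond of the furan ring and the neighbouring C6 hydroxyl, which relays its configuration to C7; the cis ring fusion is dictated by the pyranone. The precursor is a monocyclic triol: C3–C7 come from D-mannose and C10–C12 from (R)-but-3-en-2-ol; an allyl unit (C8, C9) links them by cross-metathesis. The key step gives the target directly.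

Key step: step 11

Remark on the chemistry: the labels C1–C12 and O4, O6, O10 refer to this chain numbering in every compound, whatever its systematic name.

Step 1
Reactants: 1 2,3:5,6-di-O-isopropylidene-α-D-mannofuranose
Product: 2 1,2-dideoxy-3,4:6,7-di-O-isopropylidene-D-manno-hept-1-enitol
Conditions: Ph3PCH3Br (3 equiv), KOtBu, THF, 0 °C to reflux
Reagents that add atoms: methyltriphenylphosphonium bromide, C[P+](c1ccccc1)(c1ccccc1)c1ccccc1.[Br-]
Why: Wittig methylenation of the lactol through its open-chain aldehyde should give the terminal alkene (C7=CH2) and free the future O4 hydroxyl without touching a stereocenter.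

Step 2
Reactants: 2 1,2-dideoxy-3,4:6,7-di-O-isopropylidene-D-manno-hept-1-enitol
Product: 3 1,2-dideoxy-3,4:6,7-di-O-isopropylidene-5-O-(4-methoxybenzyl)-D-manno-hept-1-enitol
Conditions: NaH, 4-methoxybenzyl chloride, Bu4NI (cat.), DMF, 0 °C to rt
Reagents that add atoms: 4-methoxybenzyl chloride, COc1ccc(CCl)cc1
Why: Williamson etherification of the only free hydroxyl masks O4, so that the later lactonization cannot give the five-membered butenolide.

Step 3
Reactants: 3 1,2-dideoxy-3,4:6,7-di-O-isopropylidene-5-O-(4-methoxybenzyl)-D-manno-hept-1-enitol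
Product: 5 5,6-dideoxy-3,4-O-isopropylidene-2-O-(4-methoxybenzyl)-aldehydo-D-arabino-hex-5-enose, via terminal diol 4 (not isolated)
Conditions: H5IO6, EtOAc, rt
Reagents that add atoms: none
Why: Periodic acid should hydrolyse the more labile terminal acetonide and cleave the released 1,2-diol in the same pot (Malaprade glycol cleavage), leaving the internal acetonide and the PMB ether and exposing C3 as the aldehyde.

Step 4
Reactants: 5 5,6-dideoxy-3,4-O-isopropylidene-2-O-(4-methoxybenzyl)-aldehydo-D-arabino-hex-5-enose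
Product: 6 methyl (2Z)-2,3,7,8-tetradeoxy-5,6-O-isopropylidene-4-O-(4-methoxybenzyl)-D-arabino-octa-2,7-dienoate
Conditions: (CF3CH2O)2P(O)CH2CO2Me, KN(SiMe3)2, 18-crown-6, THF, −78 °C
Reagents that add atoms: methyl bis(2,2,2-trifluoroethyl)phosphonoacetate, COC(=O)CP(=O)(OCC(F)(F)F)OCC(F)(F)F
Why: The Still–Gennari variant of the Horner–Wadsworth–Emmons olefination should give the Z-enoate (C1–C3) from the α-alkoxy aldehyde at low temperature without epimerizing C4.

Step 5
Reactants: 6 methyl (2Z)-2,3,7,8-tetradeoxy-5,6-O-isopropylidene-4-O-(4-methoxybenzyl)-D-arabino-octa-2,7-dienoate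
Product: 8 (5R,6R)-6-[(1R)-1-hydroxyprop-2-en-1-yl]-5-[(4-methoxybenzyl)oxy]-5,6-dihydro-2H-pyran-2-one, via dihydroxy ester 7 (not isolated)
Conditions: TsOH·H2O (cat.), MeOH, rt; then toluene, 40 °C
Reagents that add atoms: none
Why: Acid-catalysed transacetalization frees O5 and O6, and the Z-configured δ-hydroxy ester should lactonize to the six-membered ring (the seven-membered alternative through O6 is disfavoured and O4 is blocked).

Step 6
Reactants: 9 (R)-but-3-en-2-ol
Product: 10 (R)-but-3-en-2-yl benzoate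
Conditions: BzCl, pyridine, 4-(dimethylamino)pyridine (cat.), CH2Cl2, 0 °C to rt
Reagents that add atoms: benzoyl chloride, O=C(Cl)c1ccccc1
Why: Acylation of the secondary alcohol installs the C11 benzoate with the purchased (R) configuration untouched.

Step 7
Reactants: 10 (R)-but-3-en-2-yl benzoate
Product: 12 (R)-1-oxopropan-2-yl benzoate, via ozonide 11 (not isolated)
Conditions: O3, CH2Cl2, −78 °C; then Me2S, −78 °C to rt
Reagents that add atoms: ozone, [O-][O+]=O
Why: Ozonolysis with reductive work-up should give the α-benzoyloxy aldehyde (C10) under neutral conditions that do not racemize C11; it is used at once.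

Step 8
Reactants: 12 (R)-1-oxopropan-2-yl benzoate
Product: 14 (2R,3S)-3-hydroxyhex-5-en-2-yl benzoate, via borinate ester 13 (not isolated)
Conditions: (−)-Ipc2B(allyl) (from (+)-α-pinene), Et2O, −78 °C; then ethanolamine, rt
Reagents that add atoms: (−)-B-allyldiisopinocampheylborane, C=CCB([C@@H]1C[C@@H]2C[C@H]([C@H]1C)C2(C)C)[C@@H]1C[C@@H]2C[C@H]([C@H]1C)C2(C)C
Why: Brown allylboration, in which the reagent delivers allyl to the Si face, matching the Felkin–Anh (anti) preference of the α-acyloxy aldehyde, should set C10 as (S); the non-oxidative ethanolamine work-up avoids benzoyl migration.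

Step 9
Reactants: 8 (5R,6R)-6-[(1R)-1-hydroxyprop-2-en-1-yl]-5-[(4-methoxybenzyl)oxy]-5,6-dihydro-2H-pyran-2-one; 14 (2R,3S)-3-hydroxyhex-5-en-2-yl benzoate
Product: 15 (5R,6R)-6-[(1R,2E,5S,6R)-6-(benzoyloxy)-1,5-dihydroxyhept-2-en-1-yl]-5-[(4-methoxybenzyl)oxy]-5,6-dihydro-2H-pyran-2-one
Conditions: 14 (3 equiv), second-generation Hoveyda–Grubbs catalyst RuCl2(H2IMes)(=CH-C6H4-2-OiPr) (5 mol %), CH2Cl2, 40 °C
Reagents that add atoms: none
Why: Olefin cross-metathesis between the terminal allylic alcohol and the unhindered terminal homoallylic alkene used in excess should give the E-configured C7=C8 alkene, with the conjugated cis lactone alkene as a spectator.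

Step 10
Reactants: 15 (5R,6R)-6-[(1R,2E,5S,6R)-6-(benzoyloxy)-1,5-dihydroxyhept-2-en-1-yl]-5-[(4-methoxybenzyl)oxy]-5,6-dihydro-2H-pyran-2-one
Product: 16 (5R,6R)-6-[(1R,2E,5S,6R)-6-(benzoyloxy)-1,5-dihydroxyhept-2-en-1-yl]-5-hydroxy-5,6-dihydro-2H-pyran-2-one
Conditions: 2,3-dichloro-5,6-dicyano-1,4-benzoquinone (DDQ), CH2Cl2/pH 7 buffer, 0 °C
Reagents that add atoms: none
Why: Oxidative cleavage of the PMB ether under buffered neutral conditions frees O4 only at this point, so the 5-hydroxy lactone is never exposed to base (no translactonization to the butenolide, no oxa-Michael addition of O6).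

Step 11
Reactants: 16 (5R,6R)-6-[(1R,2E,5S,6R)-6-(benzoyloxy)-1,5-dihydroxyhept-2-en-1-yl]-5-hydroxy-5,6-dihydro-2H-pyran-2-one
Product: 19 target (2R,3S,4E)-3-hydroxy-5-[(2S,3R,3aR,7aR)-3-hydroxy-5-oxo-2,3,3a,7a-tetrahydro-5H-furo[3,2-b]pyran-2-yl]pent-4-en-2-yl benzoate, via selenide 17 (not isolated), via selenoxide 18 (not isolated)
Conditions: PhSeCl, CH2Cl2, −78 °C; then pyridine, 30% aq. H2O2, 0 °C to rt
Reagents that add atoms: none
Why: PhSeCl should convert the electron-rich C7=C8 alkene (the conjugated lactone alkene is inert) into a seleniranium ion that O4 opens at C7 in a 5-exo mode (anti addition, PhSe on C8), closing the tetrahydrofuran as a cis-fused bicycle; oxidation to the selenoxide and syn-elimination toward C9, away from the ring oxygen, should then give the E allylic ether. The closest known reaction type is phenylselenoetherification followed by selenoxide elimination, the standard route to 2-alkenyl tetrahydrofurans. C7 is set by substrate control: the allylic C6–O bond takes the in-plane (inside) position and the electrophile adds anti to C5, so O4 enters syn to the C6 hydroxyl (2,3-cis), as in kinetic electrophile-induced closures of 4-ene-1,3-diols and of sugar-derived alkenols; the cis fusion at C4/C5 is enforced by the existing ring, and C8 is a transient center erased by the elimination. The step needs facial selectivity (free C6 hydroxyl, kinetic conditions at −78 °C), chemoselectivity for O4 (5-exo) over O10 (5-endo onto the same carbon, slower) and regioselective elimination (the C7–H sits on an oxygen-bearing carbon and is disfavoured).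

**Compound list**

1 | 2,3:5,6-di-O-isopropylidene-α-D-mannofuranose | O[C@H]1O[C@H]([C@H]2COC(C)(C)O2)[C@@H]3OC(C)(C)O[C@H]13 | starting material
2 | 1,2-dideoxy-3,4:6,7-di-O-isopropylidene-D-manno-hept-1-enitol (free 5-OH) | C=C[C@H]1OC(C)(C)O[C@H]1[C@H](O)[C@H]2COC(C)(C)O2 | intermediate
3 | 1,2-dideoxy-3,4:6,7-di-O-isopropylidene-5-O-(4-methoxybenzyl)-D-manno-hept-1-enitol | C=C[C@H]1OC(C)(C)O[C@H]1[C@H](OCc2ccc(OC)cc2)[C@H]3COC(C)(C)O3 | intermediate
4 | 1,2-dideoxy-3,4-O-isopropylidene-5-O-(4-methoxybenzyl)-D-manno-hept-1-enitol (terminal 6,7-diol; not isolated) | C=C[C@H]1OC(C)(C)O[C@H]1[C@H](OCc2ccc(OC)cc2)[C@H](O)CO | intermediate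
5 | 5,6-dideoxy-3,4-O-isopropylidene-2-O-(4-methoxybenzyl)-aldehydo-D-arabino-hex-5-enose | C=C[C@H]1OC(C)(C)O[C@H]1[C@H](OCc2ccc(OC)cc2)C=O | intermediate
6 | methyl (2Z)-2,3,7,8-tetradeoxy-5,6-O-isopropylidene-4-O-(4-methoxybenzyl)-D-arabino-octa-2,7-dienoate | C=C[C@H]1OC(C)(C)O[C@H]1[C@H](OCc2ccc(OC)cc2)/C=C\C(=O)OC | intermediate
7 | methyl (2Z)-2,3,7,8-tetradeoxy-4-O-(4-methoxybenzyl)-D-arabino-octa-2,7-dienoate (5,6-diol; not isolated) | C=C[C@@H](O)[C@@H](O)[C@H](OCc1ccc(OC)cc1)/C=C\C(=O)OC | intermediate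
8 | (5R,6R)-6-[(1R)-1-hydroxyprop-2-en-1-yl]-5-[(4-methoxybenzyl)oxy]-5,6-dihydro-2H-pyran-2-one | O=C1C=C[C@@H](OCc2ccc(OC)cc2)[C@H](O1)[C@H](O)C=C | intermediate
9 | (R)-but-3-en-2-ol | C[C@@H](O)C=C | starting material
10 | (R)-but-3-en-2-yl benzoate | C[C@@H](OC(=O)c1ccccc1)C=C | intermediate
11 | (1R)-1-(1,2,4-trioxolan-3-yl)ethyl benzoate (ozonide, both epimers at the ring carbon; not isolated) | C[C@@H](OC(=O)c1ccccc1)C1OCOO1 | intermediate
12 | (R)-1-oxopropan-2-yl benzoate | C[C@@H](OC(=O)c1ccccc1)C=O | intermediate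
13 | (2R,3S)-2-(benzoyloxy)hex-5-en-3-yl diisopinocampheylborinate (not isolated) | C[C@@H](OC(=O)c1ccccc1)[C@H](CC=C)OB([C@@H]1C[C@@H]2C[C@H]([C@H]1C)C2(C)C)[C@@H]1C[C@@H]2C[C@H]([C@H]1C)C2(C)C | intermediate
14 | (2R,3S)-3-hydroxyhex-5-en-2-yl benzoate | C[C@@H](OC(=O)c1ccccc1)[C@@H](O)CC=C | intermediate
15 | (5R,6R)-6-[(1R,2E,5S,6R)-6-(benzoyloxy)-1,5-dihydroxyhept-2-en-1-yl]-5-[(4-methoxybenzyl)oxy]-5,6-dihydro-2H-pyran-2-one | O=C1C=C[C@@H](OCc2ccc(OC)cc2)[C@H](O1)[C@H](O)/C=C/C[C@H](O)[C@@H](C)OC(=O)c3ccccc3 | intermediate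
16 | (5R,6R)-6-[(1R,2E,5S,6R)-6-(benzoyloxy)-1,5-dihydroxyhept-2-en-1-yl]-5-hydroxy-5,6-dihydro-2H-pyran-2-one | O=C1C=C[C@@H](O)[C@H](O1)[C@H](O)/C=C/C[C@H](O)[C@@H](C)OC(=O)c2ccccc2 | intermediate
17 | selenide: 19 with C8–C9 saturated and phenylselanyl on C8 (anti adduct, 8S; not isolated) | C[C@@H](OC(=O)c1ccccc1)[C@@H](O)C[C@H]([Se]c1ccccc1)[C@@H]1O[C@@H]2C=CC(=O)O[C@@H]2[C@@H]1O | intermediate
18 | selenoxide of 17 (both configurations at selenium; not isolated) | C[C@@H](OC(=O)c1ccccc1)[C@@H](O)C[C@H]([Se](=O)c1ccccc1)[C@@H]1O[C@@H]2C=CC(=O)O[C@@H]2[C@@H]1O | intermediate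
19 | (2R,3S,4E)-3-hydroxy-5-[(2S,3R,3aR,7aR)-3-hydroxy-5-oxo-2,3,3a,7a-tetrahydro-5H-furo[3,2-b]pyran-2-yl]pent-4-en-2-yl benzoate | C[C@@H](OC(=O)c1ccccc1)[C@@H](O)/C=C/[C@@H]1O[C@@H]2C=CC(=O)O[C@@H]2[C@@H]1O | target

**Step count.** Total: 11 steps. Longest linear sequence: 8 steps (steps 1–5, 9, 10, 11).

**The three steps most likely to fail**

Step 11. What may go wrong: the seleniranium ion may be opened from the wrong alkene face, which would place the side chain trans to the C6 hydroxyl, or O10 may close in a 5-endo mode instead of O4. The fallback is a stereospecific zerovalent-palladium allylic etherification (Tsuji–Trost type on a vinyl epoxide) that sets out from lactone 8 and returns at target 19. Commercial (R)-but-3-yn-2-ol (C[C@@H](O)C#C) and vinyl bromide would be coupled (Sonogashira; PdCl2(PPh3)2, CuI, iPr2NH) to (R)-hex-5-en-3-yn-2-ol F1. NaAlH2(OCH2CH2OMe)2 should reduce the propargylic alcohol to (2R,3E)-hexa-3,5-dien-2-ol F2. Matched Sharpless epoxidation (Ti(OiPr)4, D-(−)-diisopropyl tartrate, t-BuOOH, −20 °C) should give the erythro vinyl epoxide (1R)-1-[(2R,3R)-3-ethenyloxiran-2-yl]ethan-1-ol F3, which is benzoylated (BzCl, pyridine) to (1R)-1-[(2R,3R)-3-ethenyloxiran-2-yl]ethyl benzoate F4. Cross-metathesis of F4 with 8 would give the epoxy lactone F5, and DDQ would free the C4 hydroxyl to give the epoxy diol F6. Pd(PPh3)4 in THF should then ionize the vinyl epoxide with inversion at C9, and O4 should attack C7 of the syn,syn allyl complex anti to palladium. The configuration of C9 is thereby transferred to C7 (net retention), the C8=C9 alkene forms E, and the epoxide oxygen stays on C10 as the free hydroxyl of 19.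

Step 9. What may go wrong: the ruthenium carbene formed at C7 may engage the lactone C2=C3 bond in ring-opening/ring-closing metathesis, and ruthenium hydrides may isomerize the free allylic alcohol to a ketone. The fallback unites the fragments before the lactone exists; it sets out from acetonide 3 and alcohol 14 and returns at 15. Cross-metathesis of 3 with 14 (same catalyst) should give the E-alkene F7, that is 3 with its vinyl CH2 replaced by the C8–C12 arm of 14. H5IO6 in EtOAc would give, through the terminal diol F8, the aldehyde F9. Still–Gennari olefination would give the Z-enoate F10. TsOH in MeOH would remove the acetonide, and the dihydroxy ester F11 should lactonize to 15.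

Step 8. What may go wrong: insufficient facial selectivity in the allyl transfer, or 1,2-migration of the benzoyl group from O11 to O10 when the boron alkoxide is released. The fallback sets C10 by hydroxyl-directed epoxidation instead of allylation; it sets out from 9 and returns at 14. Matched Sharpless epoxidation of 9 (Ti(OiPr)4, D-(−)-diisopropyl tartrate, t-BuOOH) should give the erythro epoxy alcohol (1R)-1-[(2S)-oxiran-2-yl]ethan-1-ol F12. Benzoylation would give (1R)-1-[(2S)-oxiran-2-yl]ethyl benzoate F13. Vinylmagnesium bromide with catalytic CuI (THF, −40 °C, cold quench) should open the epoxide at its CH2 carbon to give 14.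

Further compounds
F1 | step 11 | (R)-hex-5-en-3-yn-2-ol | C[C@@H](O)C#CC=C
F2 | step 11 | (2R,3E)-hexa-3,5-dien-2-ol | C[C@@H](O)/C=C/C=C
F3 | step 11 | (1R)-1-[(2R,3R)-3-ethenyloxiran-2-yl]ethan-1-ol | C[C@@H](O)[C@H]1O[C@@H]1C=C
F4 | step 11 | (1R)-1-[(2R,3R)-3-ethenyloxiran-2-yl]ethyl benzoate | C[C@@H](OC(=O)c1ccccc1)[C@H]1O[C@@H]1C=C
F5 | step 11 | (5R,6R)-6-[(1R,2E)-3-{(2R,3R)-3-[(1R)-1-(benzoyloxy)ethyl]oxiran-2-yl}-1-hydroxyprop-2-en-1-yl]-5-[(4-methoxybenzyl)oxy]-5,6-dihydro-2H-pyran-2-one | O=C1C=C[C@@H](OCc2ccc(OC)cc2)[C@H](O1)[C@H](O)/C=C/[C@H]2O[C@@H]2[C@@H](C)OC(=O)c3ccccc3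
F6 | step 11 | (5R,6R)-6-[(1R,2E)-3-{(2R,3R)-3-[(1R)-1-(benzoyloxy)ethyl]oxiran-2-yl}-1-hydroxyprop-2-en-1-yl]-5-hydroxy-5,6-dihydro-2H-pyran-2-one | O=C1C=C[C@@H](O)[C@H](O1)[C@H](O)/C=C/[C@H]2O[C@@H]2[C@@H](C)OC(=O)c3ccccc3
F7 | step 9 | E cross-metathesis product of 3 and 14 (3 with its vinyl CH2 replaced by the C8–C12 hydroxy benzoate arm) | C[C@@H](OC(=O)c1ccccc1)[C@@H](O)C/C=C/[C@H]2OC(C)(C)O[C@H]2[C@H](OCc3ccc(OC)cc3)[C@H]4COC(C)(C)O4
F8 | step 9 | terminal diol from F7 (terminal acetonide removed) | C[C@@H](OC(=O)c1ccccc1)[C@@H](O)C/C=C/[C@H]2OC(C)(C)O[C@H]2[C@H](OCc3ccc(OC)cc3)[C@H](O)CO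
F9 | step 9 | C3 aldehyde from F8 (glycol cleaved) | C[C@@H](OC(=O)c1ccccc1)[C@@H](O)C/C=C/[C@H]2OC(C)(C)O[C@H]2[C@H](OCc3ccc(OC)cc3)C=O
F10 | step 9 | methyl (2Z,7E) enoate from F9 (C5,C6 acetonide, C4 PMB ether) | C[C@@H](OC(=O)c1ccccc1)[C@@H](O)C/C=C/[C@H]2OC(C)(C)O[C@H]2[C@H](OCc3ccc(OC)cc3)/C=C\C(=O)OC
F11 | step 9 | methyl (2Z,7E) 5,6-dihydroxy enoate from F10 (acetonide removed) | C[C@@H](OC(=O)c1ccccc1)[C@@H](O)C/C=C/[C@@H](O)[C@@H](O)[C@H](OCc2ccc(OC)cc2)/C=C\C(=O)OC
F12 | step 8 | (1R)-1-[(2S)-oxiran-2-yl]ethan-1-ol | C[C@@H](O)[C@@H]1CO1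
F13 | step 8 | (1R)-1-[(2S)-oxiran-2-yl]ethyl benzoate | C[C@@H](OC(=O)c1ccccc1)[C@@H]1CO1
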